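The cyclohexene is cut at its own C(CH3)=CH double bond. Ring-closing metathesis forms this bond and the six-membered ring in one operation from an acyclic 2-methyl-1,7-diene aldehyde in which the three contiguous stereocentres are already in place. The step exploits the fact that the ring alkene carries only a methyl group and sits beside the allylic CH that bears the 2,6-dioxygenated aryl ring (ring A): an isopropenyl and a vinyl terminus are all that is needed. The diene aldehyde comes from an enantioenriched 3-aryl-5-methylhex-5-enal and a racemic aryl vinyl carbinol by enantioconvergent iridium/amine dual catalysis; the aroyl group (ring B), the chalcone arm and the free phenols follow.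

Key step: step 11

Assumption: the iridium catalyst with ligand (R)-L is taken to give, with H pointing away, the order aryl → vinyl → new C–C bond clockwise at the allylic centre; if the sense is the opposite, the ligand enantiomers of steps 3 and 10 are exchanged and nothing else changes.

Abbreviations: MOM = methoxymethyl. L = 5-(dinaphtho[2,1-d:1′,2′-f][1,3,2]dioxaphosphepin-4-yl)-5H-dibenzo[b,f]azepine, the phosphoramidite–olefin ligand made from (R)- or (S)-BINOL. Ring C = the 2,4-dioxygenated ring on the cyclohexene; ring D = the 4-oxygenated ring of the enone.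

Step 1
Reactants: 1 2,4-dihydroxybenzaldehyde
Product: 2 2,4-bis(methoxymethoxy)benzaldehyde
Conditions: NaH, MOMCl, DMF, 0 °C to rt
Reagents that add atoms: chloromethyl methyl ether, COCCl
Why: Williamson etherification of both phenoxides, with NaH breaking the hydrogen bond that slows the 2-OH.

Step 2
Reactants: 2 2,4-bis(methoxymethoxy)benzaldehyde
Product: 3 rac-1-[2,4-bis(methoxymethoxy)phenyl]prop-2-en-1-ol
Conditions: CH2=CHMgBr, THF, −78 °C to 0 °C; aq. NH4Cl
Reagents that add atoms: vinylmagnesium bromide, C=C[Mg]Br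
Why: Grignard 1,2-addition; the carbinol is made racemic on purpose because step 3 is enantioconvergent, and acetal protection excludes group migration onto the new alkoxide.

Step 3
Reactants: 3 rac-1-[2,4-bis(methoxymethoxy)phenyl]prop-2-en-1-ol; 4 trimethyl(2-methylallyl)silane
Product: 5 1-[(3S)-5-methylhexa-1,5-dien-3-yl]-2,4-bis(methoxymethoxy)benzene
Conditions: [Ir(cod)Cl]2 (cat.), (S)-L (cat.), Zn(OTf)2 (cat.), ClCH2CH2Cl, 25 °C
Reagents that add atoms: none
Why: Iridium-catalysed enantioconvergent allylic substitution with Hosomi–Sakurai-type capture by the allylsilane: both enantiomers of 3 ionise to one aryl allyl iridium intermediate and the ligand directs attack to one face of the benzylic terminus, which should set the 3S centre in the branched product.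

Step 4
Reactants: 5 1-[(3S)-5-methylhexa-1,5-dien-3-yl]-2,4-bis(methoxymethoxy)benzene
Product: 7 (3S)-3-[2,4-bis(methoxymethoxy)phenyl]-5-methylhex-5-en-1-ol, via alkyl catecholboronate 6 (not isolated)
Conditions: catecholborane, RhCl(PPh3)3 (cat.), THF, 0 °C to rt; then NaOH, H2O2, 0 °C
Reagents that add atoms: hydrogen peroxide, OO (hydroxyl oxygen of 7); catecholborane, B1Oc2ccccc2O1 (boron of 6)
Why: Rhodium-catalysed anti-Markovnikov hydroboration is much faster at the monosubstituted vinyl group than at the 1,1-disubstituted alkene, and oxidation of the C–B bond leaves the stereocentre untouched.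

Step 5
Reactants: 7 (3S)-3-[2,4-bis(methoxymethoxy)phenyl]-5-methylhex-5-en-1-ol
Product: 8 (3S)-3-[2,4-bis(methoxymethoxy)phenyl]-5-methylhex-5-enal
Conditions: Dess–Martin periodinane, NaHCO3, CH2Cl2, 0 °C to rt
Reagents that add atoms: none
Why: Dess–Martin oxidation under buffered conditions; the stereocentre is β to the new aldehyde and cannot epimerise.

Step 6
Reactants: 9 resorcinol
Product: 10 1,3-bis(methoxymethoxy)benzene
Conditions: NaH, MOMCl, DMF, 0 °C to rt
Reagents that add atoms: chloromethyl methyl ether, COCCl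
Why: Williamson etherification of both phenoxides.

Step 7
Reactants: 10 1,3-bis(methoxymethoxy)benzene
Product: 12 2,6-bis(methoxymethoxy)benzaldehyde, via aryllithium 11 (not isolated)
Conditions: n-BuLi, THF, 0 °C to rt; then DMF, −78 °C to rt; aq. NH4Cl
Reagents that add atoms: N,N-dimethylformamide, CN(C)C=O
Why: Directed ortho-metalation, in which the two acetal oxygens cooperate to direct lithiation to C2, followed by formylation.

Step 8
Reactants: 12 2,6-bis(methoxymethoxy)benzaldehyde
Product: 13 3-bromo-2,6-bis(methoxymethoxy)benzaldehyde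
Conditions: NBS, MeCN, 0 °C to rt
Reagents that add atoms: N-bromosuccinimide, O=C1CCC(=O)N1Br
Why: Electrophilic aromatic bromination at C3, ortho and para to the two alkoxy groups and meta to the formyl group; the bromine is the later handle for the enone arm of ring A.

Step 9
Reactants: 13 3-bromo-2,6-bis(methoxymethoxy)benzaldehyde
Product: 14 rac-1-[3-bromo-2,6-bis(methoxymethoxy)phenyl]prop-2-en-1-ol
Conditions: CH2=CHMgBr, THF, −78 °C to 0 °C; aq. NH4Cl
Reagents that add atoms: vinylmagnesium bromide, C=C[Mg]Br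
Why: Grignard 1,2-addition, faster at −78 °C than magnesium–bromine exchange; the racemic carbinol suffices because step 10 is enantioconvergent.

Step 10
Reactants: 8 (3S)-3-[2,4-bis(methoxymethoxy)phenyl]-5-methylhex-5-enal; 14 rac-1-[3-bromo-2,6-bis(methoxymethoxy)phenyl]prop-2-en-1-ol
Product: 15 (2R,3S)-3-[2,4-bis(methoxymethoxy)phenyl]-2-{(1S)-1-[3-bromo-2,6-bis(methoxymethoxy)phenyl]prop-2-en-1-yl}-5-methylhex-5-enal
Conditions: [Ir(cod)Cl]2 (cat.), (R)-L (cat.), (S)-2-{bis[3,5-bis(trifluoromethyl)phenyl](trimethylsilyloxy)methyl}pyrrolidine (cat.), (MeO)2P(O)OH (promoter), ClCH2CH2Cl, 25 °C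
Reagents that add atoms: none
Why: Stereodivergent dual catalysis (enamine activation plus iridium allylic substitution): the E-enamine of 8 with the S amine exposes one face of C2 and should set 2R, the R ligand should set 1′S at the benzylic terminus of the allyl iridium species formed from either enantiomer of 14, and catalyst control is expected to override the existing C3 centre.

Step 11
Reactants: 15 (2R,3S)-3-[2,4-bis(methoxymethoxy)phenyl]-2-{(1S)-1-[3-bromo-2,6-bis(methoxymethoxy)phenyl]prop-2-en-1-yl}-5-methylhex-5-enal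
Product: 16 (1R,2S,6S)-6-[2,4-bis(methoxymethoxy)phenyl]-2-[3-bromo-2,6-bis(methoxymethoxy)phenyl]-4-methylcyclohex-3-ene-1-carbaldehyde
Conditions: second-generation Grubbs catalyst RuCl2(=CHPh)(PCy3)(H2IMes) (cat.), CH2Cl2, 40 °C
Reagents that add atoms: none
Why: The ruthenium benzylidene initiates at the monosubstituted vinyl group, the new alkylidene adds to the isopropenyl alkene through a ruthenacyclobutane, and cycloreversion releases the ring alkene while ethylene leaves and drives the reaction. The closest known reaction type is ring-closing olefin metathesis of 2-methyl-1,7-dienes to 1-methylcyclohexenes, including dienes that carry a 2,6-dialkoxyaryl group and a formyl group on the two carbons next to the vinyl terminus. The six-membered carbocycle is closed head to head between the two alkene termini, so the C(CH3)=CH bond itself is the ring-closing bond and its cis ring geometry is the only one possible. No new stereocentre is formed; the three set in steps 3 and 10, including the formyl-bearing carbon, should survive the neutral conditions. The step needs ring closure to win over cross-metathesis, which the substrate secures because these are its only two alkenes and three branched carbons hold them close; the aryl bromide, aldehyde and acetals should not engage the catalyst.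

Step 12
Reactants: 17 2-iodoresorcinol
Product: 18 2-iodo-1,3-bis(methoxymethoxy)benzene
Conditions: NaH, MOMCl, DMF, 0 °C to rt
Reagents that add atoms: chloromethyl methyl ether, COCCl
Why: Williamson etherification of both phenoxides of the commercial iodide, in which the aryl C–I bond is inert to NaH and to the alkylating agent.

Step 13
Reactants: 18 2-iodo-1,3-bis(methoxymethoxy)benzene; 19 (E)-4,4,5,5-tetramethyl-2-(3-methylbut-1-en-1-yl)-1,3,2-dioxaborolane
Product: 20 1,3-bis(methoxymethoxy)-2-[(E)-3-methylbut-1-en-1-yl]benzene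
Conditions: Pd(OAc)2 (cat.), SPhos (cat.), K3PO4, toluene/H2O, 80 °C
Reagents that add atoms: none
Why: Suzuki–Miyaura coupling with retention of the E geometry of the alkenylboronate; the biaryl phosphine copes with the di-ortho-substituted iodide.

Step 14
Reactants: 20 1,3-bis(methoxymethoxy)-2-[(E)-3-methylbut-1-en-1-yl]benzene; 16 (1R,2S,6S)-6-[2,4-bis(methoxymethoxy)phenyl]-2-[3-bromo-2,6-bis(methoxymethoxy)phenyl]-4-methylcyclohex-3-ene-1-carbaldehyde
Product: 22 {(1R,2S,6S)-6-[2,4-bis(methoxymethoxy)phenyl]-2-[3-bromo-2,6-bis(methoxymethoxy)phenyl]-4-methylcyclohex-3-en-1-yl}{2,4-bis(methoxymethoxy)-3-[(E)-3-methylbut-1-en-1-yl]phenyl}methanol (both carbinol epimers), via aryllithium 21 (not isolated)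
Conditions: 20, s-BuLi, TMEDA, THF, −78 °C; then 16, −78 °C; aq. NH4Cl
Reagents that add atoms: none
Why: Directed ortho-lithiation of 20 at C4 (its two free ortho positions are equivalent) and 1,2-addition to the aldehyde, faster at −78 °C than enolisation or bromine–lithium exchange; the new carbinol centre is uncontrolled and is erased in step 17.

Step 15
Reactants: 23 4-(methoxymethoxy)benzaldehyde; 24 diethyl {2-[methoxy(methyl)amino]-2-oxoethyl}phosphonate
Product: 25 (E)-N-methoxy-3-[4-(methoxymethoxy)phenyl]-N-methylprop-2-enamide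
Conditions: NaH, THF, 0 °C to rt
Reagents that add atoms: none
Why: Horner–Wadsworth–Emmons olefination, which should give the E-configured acrylamide carrying ring D.

Step 16
Reactants: 22 carbinol from step 14 (both epimers); 25 (E)-N-methoxy-3-[4-(methoxymethoxy)phenyl]-N-methylprop-2-enamide
Product: 27 (E)-1-{3-[(1S,5S,6R)-6-{hydroxy[2,4-bis(methoxymethoxy)-3-((E)-3-methylbut-1-en-1-yl)phenyl]methyl}-5-[2,4-bis(methoxymethoxy)phenyl]-3-methylcyclohex-2-en-1-yl]-2,4-bis(methoxymethoxy)phenyl}-3-[4-(methoxymethoxy)phenyl]prop-2-en-1-one (both carbinol epimers), via dilithio species 26 (not isolated)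
Conditions: t-BuLi (3 equiv), THF, −78 °C; then 25, −78 °C to −40 °C; aq. NH4Cl
Reagents that add atoms: none
Why: After lithiation of the hydroxyl, bromine–lithium exchange on ring A is faster than any deprotonation at −78 °C, and the aryllithium adds once to the N-methoxy-N-methylamide (Weinreb ketone synthesis) through a chelate that releases the E enone only on work-up.

Step 17
Reactants: 27 enone carbinol from step 16 (both epimers)
Product: 28 (E)-1-{3-[(1S,5S,6R)-6-{2,4-bis(methoxymethoxy)-3-[(E)-3-methylbut-1-en-1-yl]benzoyl}-5-[2,4-bis(methoxymethoxy)phenyl]-3-methylcyclohex-2-en-1-yl]-2,4-bis(methoxymethoxy)phenyl}-3-[4-(methoxymethoxy)phenyl]prop-2-en-1-one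
Conditions: Dess–Martin periodinane, NaHCO3, CH2Cl2, 0 °C to rt
Reagents that add atoms: none
Why: Dess–Martin oxidation of the benzylic alcohol, in which both carbinol epimers converge on one ketone, the enone is inert and the buffered medium should not epimerise the α-carbon.

Step 18
Reactants: 28 heptakis(methoxymethyl) ether of the target
Product: 30 (E)-1-{3-[(1S,5S,6R)-6-{2,4-dihydroxy-3-[(E)-3-methylbut-1-en-1-yl]benzoyl}-5-(2,4-dihydroxyphenyl)-3-methylcyclohex-2-en-1-yl]-2,4-dihydroxyphenyl}-3-(4-hydroxyphenyl)prop-2-en-1-one (target CNP0140882.1), via heptakis(trimethylsilyl) ether 29 (not isolated)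
Conditions: Me3SiOTf, 2,2′-bipyridyl, CH2Cl2/MeCN, 0 °C to rt; then H2O
Reagents that add atoms: none
Why: The silyl triflate with 2,2′-bipyridyl turns aromatic methoxymethyl ethers into aryl silyl ethers under buffered, non-protic conditions and water then frees the phenols, which avoids the strong acid that could close a freed phenol onto the ring alkene or the neighbouring ketone.

Compound list
1 | 2,4-dihydroxybenzaldehyde | O=Cc1ccc(O)cc1O | starting material
2 | 2,4-bis(methoxymethoxy)benzaldehyde | O=Cc1ccc(OCOC)cc1OCOC | intermediate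
3 | rac-1-[2,4-bis(methoxymethoxy)phenyl]prop-2-en-1-ol | C=CC(O)c1ccc(OCOC)cc1OCOC | intermediate
4 | trimethyl(2-methylallyl)silane | CC(=C)C[Si](C)(C)C | starting material
5 | 1-[(3S)-5-methylhexa-1,5-dien-3-yl]-2,4-bis(methoxymethoxy)benzene | C=C[C@@H](c1ccc(OCOC)cc1OCOC)CC(C)=C | intermediate
6 | 2-{(3R)-3-[2,4-bis(methoxymethoxy)phenyl]-5-methylhex-5-en-1-yl}-1,3,2-benzodioxaborole (not isolated) | O1c2ccccc2OB1CC[C@@H](c1ccc(OCOC)cc1OCOC)CC(C)=C | intermediate
7 | (3S)-3-[2,4-bis(methoxymethoxy)phenyl]-5-methylhex-5-en-1-ol | OCC[C@@H](c1ccc(OCOC)cc1OCOC)CC(C)=C | intermediate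
8 | (3S)-3-[2,4-bis(methoxymethoxy)phenyl]-5-methylhex-5-enal | O=CC[C@@H](c1ccc(OCOC)cc1OCOC)CC(C)=C | intermediate
9 | resorcinol | Oc1cccc(O)c1 | starting material
10 | 1,3-bis(methoxymethoxy)benzene | COCOc1cccc(OCOC)c1 | intermediate
11 | [2,6-bis(methoxymethoxy)phenyl]lithium (not isolated) | [Li]c1c(OCOC)cccc1OCOC | intermediate
12 | 2,6-bis(methoxymethoxy)benzaldehyde | O=Cc1c(OCOC)cccc1OCOC | intermediate
13 | 3-bromo-2,6-bis(methoxymethoxy)benzaldehyde | O=Cc1c(OCOC)ccc(Br)c1OCOC | intermediate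
14 | rac-1-[3-bromo-2,6-bis(methoxymethoxy)phenyl]prop-2-en-1-ol | C=CC(O)c1c(OCOC)ccc(Br)c1OCOC | intermediate
15 | (2R,3S)-3-[2,4-bis(methoxymethoxy)phenyl]-2-{(1S)-1-[3-bromo-2,6-bis(methoxymethoxy)phenyl]prop-2-en-1-yl}-5-methylhex-5-enal | C=C[C@H](c1c(OCOC)ccc(Br)c1OCOC)[C@H](C=O)[C@@H](c1ccc(OCOC)cc1OCOC)CC(C)=C | intermediate
16 | (1R,2S,6S)-6-[2,4-bis(methoxymethoxy)phenyl]-2-[3-bromo-2,6-bis(methoxymethoxy)phenyl]-4-methylcyclohex-3-ene-1-carbaldehyde | CC1=C[C@H](c2c(OCOC)ccc(Br)c2OCOC)[C@H](C=O)[C@@H](c2ccc(OCOC)cc2OCOC)C1 | intermediate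
17 | 2-iodoresorcinol (2-iodobenzene-1,3-diol) | Oc1cccc(O)c1I | starting material
18 | 2-iodo-1,3-bis(methoxymethoxy)benzene | COCOc1cccc(OCOC)c1I | intermediate
19 | (E)-4,4,5,5-tetramethyl-2-(3-methylbut-1-en-1-yl)-1,3,2-dioxaborolane | CC(C)/C=C/B1OC(C)(C)C(C)(C)O1 | starting material
20 | 1,3-bis(methoxymethoxy)-2-[(E)-3-methylbut-1-en-1-yl]benzene | CC(C)/C=C/c1c(OCOC)cccc1OCOC | intermediate
21 | {2,4-bis(methoxymethoxy)-3-[(E)-3-methylbut-1-en-1-yl]phenyl}lithium (not isolated) | [Li]c1ccc(OCOC)c(/C=C/C(C)C)c1OCOC | intermediate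
22 | {(1R,2S,6S)-6-[2,4-bis(methoxymethoxy)phenyl]-2-[3-bromo-2,6-bis(methoxymethoxy)phenyl]-4-methylcyclohex-3-en-1-yl}{2,4-bis(methoxymethoxy)-3-[(E)-3-methylbut-1-en-1-yl]phenyl}methanol, both carbinol epimers | CC1=C[C@H](c2c(OCOC)ccc(Br)c2OCOC)[C@H](C(O)c2ccc(OCOC)c(/C=C/C(C)C)c2OCOC)[C@@H](c2ccc(OCOC)cc2OCOC)C1 | intermediate
23 | 4-(methoxymethoxy)benzaldehyde | O=Cc1ccc(OCOC)cc1 | starting material
24 | diethyl {2-[methoxy(methyl)amino]-2-oxoethyl}phosphonate | CCOP(=O)(CC(=O)N(C)OC)OCC | starting material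
25 | (E)-N-methoxy-3-[4-(methoxymethoxy)phenyl]-N-methylprop-2-enamide | CON(C)C(=O)/C=C/c1ccc(OCOC)cc1 | intermediate
26 | dilithio derivative of 22: lithium alkoxide and ring A aryllithium in place of bromine (not isolated) | CC1=C[C@H](c2c(OCOC)ccc([Li])c2OCOC)[C@H](C(O[Li])c2ccc(OCOC)c(/C=C/C(C)C)c2OCOC)[C@@H](c2ccc(OCOC)cc2OCOC)C1 | intermediate
27 | (E)-1-{3-[(1S,5S,6R)-6-{hydroxy[2,4-bis(methoxymethoxy)-3-((E)-3-methylbut-1-en-1-yl)phenyl]methyl}-5-[2,4-bis(methoxymethoxy)phenyl]-3-methylcyclohex-2-en-1-yl]-2,4-bis(methoxymethoxy)phenyl}-3-[4-(methoxymethoxy)phenyl]prop-2-en-1-one, both carbinol epimers | CC1=C[C@H](c2c(OCOC)ccc(C(=O)/C=C/c3ccc(OCOC)cc3)c2OCOC)[C@H](C(O)c2ccc(OCOC)c(/C=C/C(C)C)c2OCOC)[C@@H](c2ccc(OCOC)cc2OCOC)C1 | intermediate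
28 | (E)-1-{3-[(1S,5S,6R)-6-{2,4-bis(methoxymethoxy)-3-[(E)-3-methylbut-1-en-1-yl]benzoyl}-5-[2,4-bis(methoxymethoxy)phenyl]-3-methylcyclohex-2-en-1-yl]-2,4-bis(methoxymethoxy)phenyl}-3-[4-(methoxymethoxy)phenyl]prop-2-en-1-one | CC1=C[C@H](c2c(OCOC)ccc(C(=O)/C=C/c3ccc(OCOC)cc3)c2OCOC)[C@H](C(=O)c2ccc(OCOC)c(/C=C/C(C)C)c2OCOC)[C@@H](c2ccc(OCOC)cc2OCOC)C1 | intermediate
29 | heptakis(trimethylsilyl) ether of 30 (not isolated) | CC1=C[C@H](c2c(O[Si](C)(C)C)ccc(C(=O)/C=C/c3ccc(O[Si](C)(C)C)cc3)c2O[Si](C)(C)C)[C@H](C(=O)c2ccc(O[Si](C)(C)C)c(/C=C/C(C)C)c2O[Si](C)(C)C)[C@@H](c2ccc(O[Si](C)(C)C)cc2O[Si](C)(C)C)C1 | intermediate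
30 | (E)-1-{3-[(1S,5S,6R)-6-{2,4-dihydroxy-3-[(E)-3-methylbut-1-en-1-yl]benzoyl}-5-(2,4-dihydroxyphenyl)-3-methylcyclohex-2-en-1-yl]-2,4-dihydroxyphenyl}-3-(4-hydroxyphenyl)prop-2-en-1-one | CC1=C[C@H](c2c(O)ccc(C(=O)/C=C/c3ccc(O)cc3)c2O)[C@H](C(=O)c2ccc(O)c(/C=C/C(C)C)c2O)[C@@H](c2ccc(O)cc2O)C1 | target

Total step count: 18. Longest linear sequence: 11 steps (steps 1 to 5, 10, 11, 14, 16, 17, 18).

Steps most likely to fail

Step 10. The β-branched enamine may meet the di-ortho-substituted aryl allyl iridium species too slowly. Mismatched double stereodifferentiation may erode diastereocontrol, and the acidic promoter may strip acetals. The fallback sets out from 8 and 14 and returns at 15; it makes the same bond and both centres by an Ireland–Claisen rearrangement. Pinnick oxidation of 8 (NaClO2, NaH2PO4, 2-methylbut-2-ene) should give (3S)-3-[2,4-bis(methoxymethoxy)phenyl]-5-methylhex-5-enoic acid F1. 1,3-Transposition of 14 (Ph3SiOReO3 cat., Et2O) into conjugation should give (E)-3-[3-bromo-2,6-bis(methoxymethoxy)phenyl]prop-2-en-1-ol F2. Steglich esterification (DCC, DMAP) joins them as (E)-3-[3-bromo-2,6-bis(methoxymethoxy)phenyl]prop-2-en-1-yl (3S)-3-[2,4-bis(methoxymethoxy)phenyl]-5-methylhex-5-enoate F3. Enolisation with LDA in THF/DMPU and silylation with Me3SiCl place the side chain trans to the allyloxy oxygen, and the chair [3,3] shift on warming should then give the 2,3-syn acid (2R,3S)-3-[2,4-bis(methoxymethoxy)phenyl]-2-{(1S)-1-[3-bromo-2,6-bis(methoxymethoxy)phenyl]prop-2-en-1-yl}-5-methylhex-5-enoic acid F4. The face is set by the aryl-bearing C3 centre through allylic strain, so a diastereomer separation may be needed here. LiAlH4 reduction should give (2R,3S)-3-[2,4-bis(methoxymethoxy)phenyl]-2-{(1S)-1-[3-bromo-2,6-bis(methoxymethoxy)phenyl]prop-2-en-1-yl}-5-methylhex-5-en-1-ol F5, and Dess–Martin oxidation rejoins the route at 15.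

Step 16. On the fully assembled substrate, exchange may be incomplete. Ortho-deprotonation of the other acetal-bearing rings may compete, and the aryllithium may add in conjugate fashion to the acrylamide. The fallback sets out from 22 and returns at 28; it builds the enone arm by palladium catalysis and an aldol condensation. Dess–Martin oxidation of 22 should give the bromo ketone {(1R,2S,6S)-6-[2,4-bis(methoxymethoxy)phenyl]-2-[3-bromo-2,6-bis(methoxymethoxy)phenyl]-4-methylcyclohex-3-en-1-yl}{2,4-bis(methoxymethoxy)-3-[(E)-3-methylbut-1-en-1-yl]phenyl}methanone F6. Stille coupling with tributyl(1-ethoxyvinyl)stannane (Pd(PPh3)4 cat., toluene, 100 °C) and brief hydrolysis of the enol ether (dilute HCl, THF, rt) should give the ring A methyl ketone, the analogue of F6 with acetyl in place of bromine F7. Kinetic deprotonation of the acetyl methyl group (LiHMDS, THF, −78 °C), which should be much faster than removal of the hindered ring α-hydrogen, and addition to 23 give the β-hydroxy ketone, the aldol adduct of F7 with 23 F8. Mesylation and elimination (MsCl, Et3N) should then give 28.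

Step 18. Seven acetals may not all leave, which gives inseparable partly protected mixtures. A freed ortho-phenol of ring A may also close onto the neighbouring ketone or the ring alkene during hydrolysis and chromatography. The fallback sets out from 28 and returns at 30. The phenols are not isolated free after acetal cleavage: the crude silyl ether mixture 29 is quenched with methanol and acetylated at once (Ac2O, pyridine, DMAP). This gives the heptaacetate of 30 F9, which can be purified on silica. Mild methanolysis (K2CO3, MeOH, 0 °C) as the very last operation then releases 30 without acid.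

Further compounds
F1 | step 10 | (3S)-3-[2,4-bis(methoxymethoxy)phenyl]-5-methylhex-5-enoic acid | OC(=O)C[C@@H](c1ccc(OCOC)cc1OCOC)CC(C)=C
F2 | step 10 | (E)-3-[3-bromo-2,6-bis(methoxymethoxy)phenyl]prop-2-en-1-ol | OC/C=C/c1c(OCOC)ccc(Br)c1OCOC
F3 | step 10 | (E)-3-[3-bromo-2,6-bis(methoxymethoxy)phenyl]prop-2-en-1-yl (3S)-3-[2,4-bis(methoxymethoxy)phenyl]-5-methylhex-5-enoate | O=C(OC/C=C/c1c(OCOC)ccc(Br)c1OCOC)C[C@@H](c1ccc(OCOC)cc1OCOC)CC(C)=C
F4 | step 10 | (2R,3S)-3-[2,4-bis(methoxymethoxy)phenyl]-2-{(1S)-1-[3-bromo-2,6-bis(methoxymethoxy)phenyl]prop-2-en-1-yl}-5-methylhex-5-enoic acid | C=C[C@H](c1c(OCOC)ccc(Br)c1OCOC)[C@H](C(=O)O)[C@@H](c1ccc(OCOC)cc1OCOC)CC(C)=C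
F5 | step 10 | (2R,3S)-3-[2,4-bis(methoxymethoxy)phenyl]-2-{(1S)-1-[3-bromo-2,6-bis(methoxymethoxy)phenyl]prop-2-en-1-yl}-5-methylhex-5-en-1-ol | C=C[C@H](c1c(OCOC)ccc(Br)c1OCOC)[C@H](CO)[C@@H](c1ccc(OCOC)cc1OCOC)CC(C)=C
F6 | step 16 | {(1R,2S,6S)-6-[2,4-bis(methoxymethoxy)phenyl]-2-[3-bromo-2,6-bis(methoxymethoxy)phenyl]-4-methylcyclohex-3-en-1-yl}{2,4-bis(methoxymethoxy)-3-[(E)-3-methylbut-1-en-1-yl]phenyl}methanone | CC1=C[C@H](c2c(OCOC)ccc(Br)c2OCOC)[C@H](C(=O)c2ccc(OCOC)c(/C=C/C(C)C)c2OCOC)[C@@H](c2ccc(OCOC)cc2OCOC)C1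
F7 | step 16 | analogue of F6 with acetyl in place of bromine on ring A | CC1=C[C@H](c2c(OCOC)ccc(C(C)=O)c2OCOC)[C@H](C(=O)c2ccc(OCOC)c(/C=C/C(C)C)c2OCOC)[C@@H](c2ccc(OCOC)cc2OCOC)C1
F8 | step 16 | aldol adduct of F7 with 23 (β-hydroxy ketone, both carbinol epimers) | CC1=C[C@H](c2c(OCOC)ccc(C(=O)CC(O)c3ccc(OCOC)cc3)c2OCOC)[C@H](C(=O)c2ccc(OCOC)c(/C=C/C(C)C)c2OCOC)[C@@H](c2ccc(OCOC)cc2OCOC)C1
F9 | step 18 | heptaacetate of 30 | CC1=C[C@H](c2c(OC(C)=O)ccc(C(=O)/C=C/c3ccc(OC(C)=O)cc3)c2OC(C)=O)[C@H](C(=O)c2ccc(OC(C)=O)c(/C=C/C(C)C)c2OC(C)=O)[C@@H](c2ccc(OC(C)=O)cc2OC(C)=O)C1
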